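## Retrosynthetic overview

1. The ten-membered carbocycle is closed last, at C7–C8. A C8 α-keto radical (from iodomethyl ketone 26) adds to C7 of an allyl ethyl sulfone and the C11 radical ejects EtSO2•, so ring closure, the C7 stereocentre and the isopropenyl group arise in one event.
2. 26 ⇐ bis-angelate Weinreb amide 23 (C8 from LiCH2I) ⇐ diol 20 ⇐ aminolysis of epoxy δ-lactone 19.
3. 19 ⇐ epoxy aldehyde 13 + vinyl iodide 18 (C6–C7; Felkin-type addition sets C6).
4. 13 ⇐ dihydropyranone 11. This temporary O3–C9 lactone (by RCM) fixes the cis C1=C10 geometry and steers the C1–C10 epoxide anti to the C3 side chain. 11 ⇐ epoxy alcohol 8 (OH-directed C4–C5 epoxide) ⇐ Brown allylation of Z-enal 4 ⇐ 3-methylfuran-2(5H)-one.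
5. Ring order: C4–C5 oxirane → temporary δ-lactone → C1–C10 oxirane → lactone opened → carbocycle.

Assumption/notation: germacrane-type locants are used for all intermediates (ring C1–C10; C1 and C5 = epoxide CH, C4 and C10 = epoxide C–CH3, C3 and C6 = CH–O, C7 = CH–isopropenyl, C8 = CH2, C9 = C=O, C11–C13 = isopropenyl). The target SMILES is read as (1R,3S,4R,5S,6S,7S,10R), both oxiranes cis, both esters angelates (Z).

## Route

Step 1
Reactants: 1 3-methylfuran-2(5H)-one
Product: 2 (Z)-4-hydroxy-N-methoxy-N,2-dimethylbut-2-enamide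
Conditions: MeNH(OMe)·HCl, AlMe3, CH2Cl2, 0 °C → rt; Rochelle salt work-up, crude used at once
Reagents that add atoms: N,O-dimethylhydroxylamine hydrochloride, CNOC.Cl
Why: Weinreb aminolysis of the lactone by the weakly basic aluminium amide (1,2-attack, no γ-deprotonation); the ring geometry is carried over as the Z-alkene (C3 and C6 cis).

Step 2
Reactants: 2 (Z)-4-hydroxy-N-methoxy-N,2-dimethylbut-2-enamide
Product: 3 (Z)-N-methoxy-N,2-dimethyl-4-(triethylsilyloxy)but-2-enamide
Conditions: TESCl, imidazole, CH2Cl2, 0 °C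
Reagents that add atoms: chlorotriethylsilane, CC[Si](Cl)(CC)CC
Why: Standard silylation of the primary alcohol, which also blocks relactonisation.

Step 3
Reactants: 3 (Z)-N-methoxy-N,2-dimethyl-4-(triethylsilyloxy)but-2-enamide
Product: 4 (Z)-2-methyl-4-(triethylsilyloxy)but-2-enal
Conditions: DIBAL-H, THF, −78 °C; Rochelle salt
Reagents that add atoms: none
Why: Weinreb amide reduction stops at the aldehyde through the chelated tetrahedral intermediate; at −78 °C with neutral work-up the Z-enal does not isomerise.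

Step 4
Reactants: 4 (Z)-2-methyl-4-(triethylsilyloxy)but-2-enal; 5 allylmagnesium bromide
Product: 7 (2Z,4S)-3-methyl-1-(triethylsilyloxy)hepta-2,6-dien-4-ol, via allylborane 6 (not isolated)
Conditions: 5, (−)-Ipc2BOMe, Et2O, 0 °C → rt; then 4, −78 °C; NaOH, H2O2
Reagents that add atoms: none
Why: Brown asymmetric allylboration through a Zimmerman–Traxler chair; the reagent from (+)-α-pinene attacks the Si face and sets C3 as S (the antipodal borane would give the enantiomeric series).

Step 5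
Reactants: 7 (2Z,4S)-3-methyl-1-(triethylsilyloxy)hepta-2,6-dien-4-ol
Product: 8 (1S)-1-[(2R,3S)-2-methyl-3-(triethylsilyloxymethyl)oxiran-2-yl]but-3-en-1-ol
Conditions: mCPBA (1.05 eq), NaHCO3, CH2Cl2, −10 °C
Reagents that add atoms: mCPBA, OOC(=O)c1cccc(Cl)c1
Why: Henbest hydroxyl-directed epoxidation: A(1,3) strain with the cis C6 substituent holds C3–H in the alkene plane, so the H-bonded peracid is delivered to the OH face and gives the threo (4R,5S) cis-epoxide; the terminal alkene is far less nucleophilic.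

Step 6
Reactants: 8 (1S)-1-[(2R,3S)-2-methyl-3-(triethylsilyloxymethyl)oxiran-2-yl]but-3-en-1-ol; 9 methacryloyl chloride
Product: 10 (1S)-1-[(2R,3S)-2-methyl-3-(triethylsilyloxymethyl)oxiran-2-yl]but-3-en-1-yl 2-methylprop-2-enoate
Conditions: Et3N, DMAP (cat.), CH2Cl2, 0 °C
Reagents that add atoms: none
Why: Ordinary acylation of the secondary alcohol; it brings in C9, C10 and C14.

Step 7
Reactants: 10 (1S)-1-[(2R,3S)-2-methyl-3-(triethylsilyloxymethyl)oxiran-2-yl]but-3-en-1-yl 2-methylprop-2-enoate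
Product: 11 (6S)-3-methyl-6-[(2R,3S)-2-methyl-3-(triethylsilyloxymethyl)oxiran-2-yl]-5,6-dihydro-2H-pyran-2-one
Conditions: Grubbs II (5 mol %), CH2Cl2 (5 mM), 40 °C
Reagents that add atoms: none
Why: Ring-closing metathesis of a homoallyl methacrylate; the six-membered ring forces the C1=C10 alkene to be cis (C9 and C2 cis).

Step 8
Reactants: 11 (6S)-3-methyl-6-[(2R,3S)-2-methyl-3-(triethylsilyloxymethyl)oxiran-2-yl]-5,6-dihydro-2H-pyran-2-one
Product: 12 (1R,4S,6R)-1-methyl-4-[(2R,3S)-2-methyl-3-(triethylsilyloxymethyl)oxiran-2-yl]-3,7-dioxabicyclo[4.1.0]heptan-2-one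
Conditions: t-BuOOH (anhydrous), DBU, CH2Cl2, 0 °C → rt
Reagents that add atoms: tert-butyl hydroperoxide, CC(C)(C)OO
Why: Weitz–Scheffer nucleophilic epoxidation: t-BuOO− adds axially to C1 of the half-chair lactone anti to the pseudo-equatorial C3 side chain, giving the cis-fused (1R,10R) epoxide.

Step 9
Reactants: 12 (1R,4S,6R)-1-methyl-4-[(2R,3S)-2-methyl-3-(triethylsilyloxymethyl)oxiran-2-yl]-3,7-dioxabicyclo[4.1.0]heptan-2-one
Product: 13 (2R,3R)-3-methyl-3-[(1R,4S,6R)-1-methyl-2-oxo-3,7-dioxabicyclo[4.1.0]heptan-4-yl]oxirane-2-carbaldehyde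
Conditions: (COCl)2, DMSO, CH2Cl2, −78 → −40 °C; Et3N, → 0 °C; crude used directly
Reagents that add atoms: none
Why: Swern oxidation that converts a primary TES ether directly into the aldehyde (the chlorosulfonium salt cleaves the Si–O bond), so no separate deprotection is needed; the oxirane C5–H does not enolise (C5 reads R here only because CHO outranks C4).

Step 10
Reactants: 14 prop-2-yn-1-ol
Product: 16 (E)-3-iodo-2-methylprop-2-en-1-ol, via alkenylalane 15 (not isolated)
Conditions: AlMe3, Cp2ZrCl2 (25 mol %), CH2Cl2, 0 °C → rt; then I2, THF, −30 °C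
Reagents that add atoms: trimethylaluminium, C[Al](C)C; iodine, II
Why: Negishi zirconium-catalysed carboalumination (syn addition, methyl to the internal carbon) followed by iodinolysis with retention gives the E-vinyl iodide.

Step 11
Reactants: 16 (E)-3-iodo-2-methylprop-2-en-1-ol
Product: 18 (E)-3-(ethylsulfonyl)-1-iodo-2-methylprop-1-ene, via mesylate 17 (not isolated)
Conditions: MsCl, Et3N, CH2Cl2, −10 °C; then EtSO2Na, DMF, rt
Reagents that add atoms: sodium ethanesulfinate, [Na+].CCS(=O)[O-]; methanesulfonyl chloride, CS(Cl)(=O)=O (in intermediate 17 only)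
Why: Allylic mesylate formation and SN2 S-alkylation of the sulfinate; the vinyl iodide is untouched.

Step 12
Reactants: 13 (2R,3R)-3-methyl-3-[(1R,4S,6R)-1-methyl-2-oxo-3,7-dioxabicyclo[4.1.0]heptan-4-yl]oxirane-2-carbaldehyde; 18 (E)-3-(ethylsulfonyl)-1-iodo-2-methylprop-1-ene
Product: 19 (1R,4S,6R)-4-{(2R,3S)-3-[(1S,2E)-4-(ethylsulfonyl)-1-hydroxy-3-methylbut-2-en-1-yl]-2-methyloxiran-2-yl}-1-methyl-3,7-dioxabicyclo[4.1.0]heptan-2-one
Conditions: CrCl2 (6 eq), NiCl2 (1 mol %), DMSO, rt
Reagents that add atoms: none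
Why: Nozaki–Hiyama–Kishi coupling: the alkenylchromium species (geometry retained) adds to the cis-epoxy aldehyde in the Felkin–Anh/Cornforth sense, on the face away from the cis C4 substituent, giving the erythro 6S carbinol; sulfone, lactone and epoxides tolerate Cr(II).

Step 13
Reactants: 19 (1R,4S,6R)-4-{(2R,3S)-3-[(1S,2E)-4-(ethylsulfonyl)-1-hydroxy-3-methylbut-2-en-1-yl]-2-methyloxiran-2-yl}-1-methyl-3,7-dioxabicyclo[4.1.0]heptan-2-one
Product: 20 (2R,3R)-3-[(2S)-2-{(2R,3S)-3-[(1S,2E)-4-(ethylsulfonyl)-1-hydroxy-3-methylbut-2-en-1-yl]-2-methyloxiran-2-yl}-2-hydroxyethyl]-N-methoxy-N,2-dimethyloxirane-2-carboxamide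
Conditions: MeNH(OMe)·HCl, i-PrMgCl, THF, −20 °C
Reagents that add atoms: N,O-dimethylhydroxylamine hydrochloride, CNOC.Cl
Why: Weinreb aminolysis of the activated epoxy-lactone by ClMgN(OMe)Me opens the temporary ring, frees 3-OH and leaves C9 as an amide; no stereocentre is touched.

Step 14
Reactants: 20 the Weinreb amide diol of step 13; 21 angelic acid [(Z)-2-methylbut-2-enoic acid]
Product: 23 bis-angelate Weinreb amide (20 esterified at O3 and O6 as (Z)-2-methylbut-2-enoates), via mixed anhydride 22 (not isolated)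
Conditions: 21, 2,4,6-Cl3C6H2COCl, Et3N, PhMe, rt; then 20, 70 °C
Reagents that add atoms: 2,4,6-trichlorobenzoyl chloride, O=C(Cl)c1c(Cl)cc(Cl)cc1Cl (in intermediate 22 only)
Why: Yamaguchi esterification without DMAP acylates both secondary alcohols and keeps the angelate Z geometry (no conjugate-addition pathway to tiglate).

Step 15
Reactants: 23 bis-angelate Weinreb amide; 24 diiodomethane
Product: 26 iodomethyl ketone (23 in which C(=O)N(OMe)Me has become C9(=O)–C8H2I), via iodomethyllithium 25 (not isolated)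
Conditions: 24 (3 eq), MeLi·LiBr (2.8 eq, slow addition), THF/Et2O, −78 °C; NH4Cl at −78 °C
Reagents that add atoms: methyllithium, C[Li] (lithium in intermediate 25 only)
Why: Carbenoid homologation: LiCH2I, made in the presence of the substrate, adds to the α-alkoxy-activated Weinreb amide and the chelated tetrahedral intermediate prevents over-addition, while the hindered conjugated angelates react more slowly.

Step 16
Reactants: 26 iodomethyl ketone
Product: 27 target, (1R,3S,4R,5S,6S,7S,10R)-1,10:4,5-diepoxy-9-oxogermacr-11-ene-3,6-diyl bis[(Z)-2-methylbut-2-enoate]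
Conditions: dilauroyl peroxide (4 × 10 mol %), NaHCO3 (solid), PhCl (degassed, 2 mM), 100 °C
Reagents that add atoms: none
Why: Proposed new method: a macrocyclising (10-exo) version of the tin-free radical allylation of α-iodo carbonyl compounds with allyl ethyl sulfones (closest known reaction type, so far intermolecular): the electrophilic C8 α-keto radical adds to C7 of the electron-rich trisubstituted alkene, the tertiary C11 radical expels EtSO2• (→ SO2 + Et•, which abstracts iodine from the next molecule of 26), so the isopropenyl group forms regiospecifically; A(1,3) strain with the C13 methyl holds C6–H in the alkene plane and the tethered radical attacks the face anti to the C6 ester (the face carrying C5 and the chain), giving 7S; the two cis-epoxides act as turn elements and high dilution suppresses oligomers.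

## Compound list

1 | 3-methylfuran-2(5H)-one | CC1=CCOC1=O | starting material
2 | (Z)-4-hydroxy-N-methoxy-N,2-dimethylbut-2-enamide | CON(C)C(=O)/C(C)=C\CO | intermediate
3 | (Z)-N-methoxy-N,2-dimethyl-4-(triethylsilyloxy)but-2-enamide | CON(C)C(=O)/C(C)=C\CO[Si](CC)(CC)CC | intermediate
4 | (Z)-2-methyl-4-(triethylsilyloxy)but-2-enal | O=C/C(C)=C\CO[Si](CC)(CC)CC | intermediate
5 | allylmagnesium bromide | C=CC[Mg]Br | starting material
6 | (−)-B-allyldiisopinocampheylborane | C=CCB([C@@H]1C[C@@H]2C[C@@H](C2(C)C)[C@H]1C)[C@@H]1C[C@@H]2C[C@@H](C2(C)C)[C@H]1C | intermediate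
7 | (2Z,4S)-3-methyl-1-(triethylsilyloxy)hepta-2,6-dien-4-ol | C=CC[C@H](O)/C(C)=C\CO[Si](CC)(CC)CC | intermediate
8 | (1S)-1-[(2R,3S)-2-methyl-3-(triethylsilyloxymethyl)oxiran-2-yl]but-3-en-1-ol | C=CC[C@H](O)[C@@]1(C)O[C@H]1CO[Si](CC)(CC)CC | intermediate
9 | methacryloyl chloride | CC(=C)C(Cl)=O | starting material
10 | (1S)-1-[(2R,3S)-2-methyl-3-(triethylsilyloxymethyl)oxiran-2-yl]but-3-en-1-yl 2-methylprop-2-enoate | C=CC[C@H](OC(=O)C(C)=C)[C@@]1(C)O[C@H]1CO[Si](CC)(CC)CC | intermediate
11 | (6S)-3-methyl-6-[(2R,3S)-2-methyl-3-(triethylsilyloxymethyl)oxiran-2-yl]-5,6-dihydro-2H-pyran-2-one | O=C1O[C@@H](CC=C1C)[C@@]2(C)O[C@H]2CO[Si](CC)(CC)CC | intermediate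
12 | (1R,4S,6R)-1-methyl-4-[(2R,3S)-2-methyl-3-(triethylsilyloxymethyl)oxiran-2-yl]-3,7-dioxabicyclo[4.1.0]heptan-2-one | O=C1O[C@@H](C[C@H]2O[C@@]12C)[C@@]3(C)O[C@H]3CO[Si](CC)(CC)CC | intermediate
13 | (2R,3R)-3-methyl-3-[(1R,4S,6R)-1-methyl-2-oxo-3,7-dioxabicyclo[4.1.0]heptan-4-yl]oxirane-2-carbaldehyde | O=C1O[C@@H](C[C@H]2O[C@@]12C)[C@@]3(C)O[C@H]3C=O | intermediate
14 | prop-2-yn-1-ol | C#CCO | starting material
15 | dimethylaluminium (E)-3-(dimethylalumanyl)-2-methylprop-2-en-1-olate | C[Al](C)OC/C(C)=C/[Al](C)C | intermediate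
16 | (E)-3-iodo-2-methylprop-2-en-1-ol | OC/C(C)=C/I | intermediate
17 | (E)-3-iodo-2-methylprop-2-en-1-yl methanesulfonate | CS(=O)(=O)OC/C(C)=C/I | intermediate
18 | (E)-3-(ethylsulfonyl)-1-iodo-2-methylprop-1-ene | CCS(=O)(=O)C/C(C)=C/I | intermediate
19 | (1R,4S,6R)-4-{(2R,3S)-3-[(1S,2E)-4-(ethylsulfonyl)-1-hydroxy-3-methylbut-2-en-1-yl]-2-methyloxiran-2-yl}-1-methyl-3,7-dioxabicyclo[4.1.0]heptan-2-one | O=C1O[C@@H](C[C@H]2O[C@@]12C)[C@@]3(C)O[C@H]3[C@@H](O)/C=C(\C)CS(=O)(=O)CC | intermediate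
20 | (2R,3R)-3-[(2S)-2-{(2R,3S)-3-[(1S,2E)-4-(ethylsulfonyl)-1-hydroxy-3-methylbut-2-en-1-yl]-2-methyloxiran-2-yl}-2-hydroxyethyl]-N-methoxy-N,2-dimethyloxirane-2-carboxamide | CON(C)C(=O)[C@]1(C)O[C@@H]1C[C@H](O)[C@@]1(C)O[C@H]1[C@@H](O)/C=C(\C)CS(=O)(=O)CC | intermediate
21 | angelic acid, (Z)-2-methylbut-2-enoic acid | C/C=C(/C)C(O)=O | starting material
22 | (Z)-2-methylbut-2-enoic 2,4,6-trichlorobenzoic anhydride | C/C=C(/C)C(=O)OC(=O)c1c(Cl)cc(Cl)cc1Cl | intermediate
23 | bis-angelate Weinreb amide (20 with O3 and O6 as (Z)-2-methylbut-2-enoates; 1R,3S,4R,5S,6S,10R; 7E) | CON(C)C(=O)[C@]1(C)O[C@@H]1C[C@H](OC(=O)/C(C)=C\C)[C@@]1(C)O[C@H]1[C@@H](OC(=O)/C(C)=C\C)/C=C(\C)CS(=O)(=O)CC | intermediate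
24 | diiodomethane | ICI | starting material
25 | iodomethyllithium | [Li]CI | intermediate
26 | iodomethyl ketone (23 with C9(=O)–C8H2I in place of the amide; 1R,3S,4R,5S,6S,10R; 7E) | ICC(=O)[C@]1(C)O[C@@H]1C[C@H](OC(=O)/C(C)=C\C)[C@@]1(C)O[C@H]1[C@@H](OC(=O)/C(C)=C\C)/C=C(\C)CS(=O)(=O)CC | intermediate
27 | target, (1R,3S,4R,5S,6S,7S,10R)-1,10:4,5-diepoxy-9-oxogermacr-11-ene-3,6-diyl bis[(Z)-2-methylbut-2-enoate] | C=C(C)[C@@H]1CC(=O)[C@]2(C)O[C@@H]2C[C@H](OC(=O)/C(C)=C\C)[C@@]2(C)O[C@H]2[C@H]1OC(=O)/C(C)=C\C | target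

## Step count and risks

Total: 16 steps. Longest linear sequence: 14 steps (1–9, 12–16); steps 10–11 make the side fragment 18.

The three steps most likely to fail:

Step 16 (radical macrocyclisation; an untested 10-exo closure that also sets C7). The fallback sets out from 26 and returns at 27. The iodide is displaced with potassium O-ethyl xanthate (acetone, 0 °C) to give the S-(2-oxoalkyl) O-ethyl xanthate F1. F1 is then cyclised in a degenerative xanthate group-transfer manifold (dilauroyl peroxide in portions, refluxing 1,2-dichloroethane or chlorobenzene, 2–5 mM). Here the α-keto radical is stored reversibly as the dormant xanthate between additions instead of depending on an iodine-atom chain, which suits a slow ring closure; the same addition at C7 and loss of EtSO2• (whose ethyl radical carries the xanthate away) gives 27.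

Step 15 (carbenoid addition next to two angelates and an acidic allyl sulfone). The fallback sets out from 23 and returns at 26, replacing the carbenoid homologation by enolate α-iodination. MeMgBr (THF, −40 °C) converts the Weinreb amide into the methyl ketone F2, which can enolise only towards C8 because C10 is quaternary. Internal-quench silylation (LiHMDS, TMSCl, THF, −78 °C) gives the silyl enol ether F3, and N-iodosuccinimide (THF, −78 → 0 °C) iodinates it to 26.

Step 12 (diastereoselectivity at C6 in the addition to the epoxy aldehyde). The fallback sets out from 19 obtained as a C6-epimer mixture and returns at 19, replacing substrate control by reagent control. Dess–Martin oxidation (NaHCO3, CH2Cl2) gives the epoxy enone F4. Corey–Bakshi–Shibata reduction ((S)-Me-CBS, catecholborane, toluene, −78 °C, with the alkenyl group as the large substituent; the antipodal catalyst if the sense proves opposite) returns the 6S alcohol 19.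

## Further compounds

F1 | step 16 | S-(2-oxoalkyl) O-ethyl xanthate of 26 (SC(=S)OEt in place of iodine at C8) | CCOC(=S)SCC(=O)[C@]1(C)O[C@@H]1C[C@H](OC(=O)/C(C)=C\C)[C@@]1(C)O[C@H]1[C@@H](OC(=O)/C(C)=C\C)/C=C(\C)CS(=O)(=O)CC
F2 | step 15 | methyl ketone (23 with C9(=O)–C8H3 in place of the amide) | CC(=O)[C@]1(C)O[C@@H]1C[C@H](OC(=O)/C(C)=C\C)[C@@]1(C)O[C@H]1[C@@H](OC(=O)/C(C)=C\C)/C=C(\C)CS(=O)(=O)CC
F3 | step 15 | trimethylsilyl enol ether of F2 (C8=C9–OSiMe3) | C=C(O[Si](C)(C)C)[C@]1(C)O[C@@H]1C[C@H](OC(=O)/C(C)=C\C)[C@@]1(C)O[C@H]1[C@@H](OC(=O)/C(C)=C\C)/C=C(\C)CS(=O)(=O)CC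
F4 | step 12 | C6 ketone of 19 (epoxy enone) | O=C1O[C@@H](C[C@H]2O[C@@]12C)[C@@]3(C)O[C@H]3C(=O)/C=C(\C)CS(=O)(=O)CC
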